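A small charge of Ry starts to turn over the moment it enters, so what you count is exposure: the minutes the whole charge has on average spent in the flask. Under a steady feed, exposure is 0.562 min at 1.50 min; once the feed ends, it is the time minus half the dosing time.

| setting | red | green | blue | flask |
|---|---|---|---|---|
| Ry | 0.50 M (fed, over 2.0 min) | 0.50 M (fed, over 2.0 min) | 0.50 M (fed, over 2.0 min) | 0.50 M (fed, over 2.0 min) |
| Ul | 2 equiv | 4.5 equiv | 3 equiv | 3.00 equiv |
| Xa | 0.95 equiv | 0.95 equiv | 1.4 equiv | 0.950 equiv |
| remark | run made earlier | run made earlier | run made earlier |  |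
| time |  |  |  | 15 min |

| red: time / min | red: UlYm / % | green: time / min | green: UlYm / % | blue: time / min | blue: UlYm / % |
|---|---|---|---|---|---|
| 1.50 | 9.0 | 1.50 | 9.2 | 1.50 | 9.3 |
| 3.00 | 26.9 | 3.00 | 28.1 | 3.00 | 26.5 |
| 6.00 | 37.1 | 6.00 | 40.0 | 6.00 | 38.8 |
| 12.0 | 33.6 | 12.0 | 34.0 | 12.0 | 33.1 |

(each reading ± 0.5 percentage points)

- percentages count the whole charge, also what has not yet gone in

- the best time, 15 min at the latest, for UlYm
- the amount of UlYm, in percent of the Ry charged, at that time
- the first time at which UlYm reaches 20%, in the same percent, in min

Divide the first reading, averaged over the earlier runs, by that exposure. This gives 0.163 min⁻¹, the early turnover rate, UlYm formed per minute of exposure.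

The nearest neighbour of the flask is blue, with the same 3 equiv of Ul but 1.4 equiv of Xa against 0.950 equiv. Blue's first reading stands 0.3 percentage points from red's, less than the scatter of 0.5 points, so I expect the flask to start on the same line as both. Blue doesn't stay on it. At 6.00 min the line asks for 81.5%, and blue reads about half of that, 38.8%, between red and green. By 12.0 min it has fallen to 33.1%.

My own reckoning puts the flask's top near 6.00 min at about 38.5%, the mean of red and green there, which have its Xa and bracket its Ul. The line crosses the level asked at 2.23 min.

The forecast gives a best time of 6.5 min (5.3 min to 7.8 min), a best amount of 39% (37.8% to 40.5%) and a first crossing at 2.4 min (2.15 min to 2.65 min), holding that the flask “should sit mid-pack”; its top is later than mine, and so is its crossing.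

The simulation gives a best time of 6.68 min, a best amount of 39.3% and a first crossing at 2.28 min.

    Xa + Ym → XaYm (k = 0.230 M⁻¹ s⁻¹)
    Ry → Ym (k = 0.00380 s⁻¹)
    Xa ⇌ Aj (K = 0.450, k = 0.00660 s⁻¹)
    Ul + Ym → UlYm (k = 1.10 M⁻¹ s⁻¹)
    UlYm ⇌ Xi (K = 2.70, k = 0.00350 s⁻¹)

In the flask the line gives 16.3% at the end of the feed, where 16.2% stands, and its crossing at 2.23 min falls just before the simulated 2.28 min. Read the same flask at 4.0 min and the line asks for 48.9%, but that neighbour holds 34.1% of UlYm, and against the 15 points between the two it holds 12.5% as Xi. Take away the step UlYm ⇌ Xi, the largest single effect, and the highest amount of UlYm in the flask goes from 39.3% to 90.9%.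

Readings and results were generated by integration with made-up constants; noise was put on by code.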